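**Plan**

Numbering: ring C1–C6 (C1 quaternary, C2 and C5 carbonyls, C3=C4), arm C7H2–C8O2Me, side chain C1'–C16'. C1 is α to the ring ketone C2 and β to the ester carbonyl C8 (a 1,4-dicarbonyl pattern), so the C1–C2 bond is cut to an acyl anion at C2 and a C1=C7 enoate.
Further cuts: C3=C4 (late dehydrogenation), C1–C1' (alkenyl–allyl coupling), C4–C5 and C5–C6 (two alkylations of 1,3-dithiane, the masked C5 ketone), C12'–C13' (allylboration), C14'=C15' (cross-metathesis).
Forward: farnesyl acetate is oxidised at C12', extended to the anti-diol acetonide and converted into the C1' bromide. The dithiane linchpin is carried to a β-stannyl enoate and joined to the bromide. The aldehyde is unmasked and the only ring is closed by the carbene-catalysed step; dithiane and acetonide are then removed and C3=C4 is introduced.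
Stereochemistry: 12'S,13'R from a reagent-controlled (E)-γ-silylallylboration with Tamao oxidation; C1 from the chiral triazolylidene. The alkene geometries come from farnesyl acetate, an E-selective SeO2 oxidation and a chelation-controlled stannylcupration, which places the tether trans to the ester in the ring-closure precursor.

Key step: step 15

Assumption: the (5aS,10bR) antipode of the aminoindanol-derived triazolium salt is taken to deliver C2 to the Re face of C1 in the (E)-enoate; the enantiomeric salt is equally available and would be used if the sense proves opposite.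

**Route**

Step 1
Reactants: 1 (2E,6E)-farnesyl acetate
Product: 2 (2E,6E,10E)-12-hydroxy-3,7,11-trimethyldodeca-2,6,10-trien-1-yl acetate
Conditions: SeO2 (cat.), t-BuOOH, salicylic acid (cat.), CH2Cl2, 23 °C
Reagents that add atoms: tert-butyl hydroperoxide, CC(C)(C)OO
Why: The SeO2/t-BuOOH allylic oxidation (ene reaction, then [2,3]-sigmatropic shift) should attack the terminal isopropylidene, the most electron-rich alkene and the one farthest from the acetate, at its (E)-methyl group and give the (E)-allylic alcohol.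

Step 2
Reactants: 2
Product: 3 (2E,6E,10E)-3,7,11-trimethyl-12-oxododeca-2,6,10-trien-1-yl acetate
Conditions: MnO2, CH2Cl2, 23 °C
Reagents that add atoms: none
Why: MnO2 oxidation is selective for allylic alcohols and should give the (E)-enal without touching the other alkenes or the acetate.

Step 3
Reactants: 3
Product: 5 (2E,6E,10E,12S,13R)-3,7,11-trimethylpentadeca-2,6,10,14-tetraene-1,12,13-triol, via silyl borinate 4 (not isolated)
Conditions: allyl(diisopropylamino)dimethylsilane, n-BuLi, TMEDA, Et2O, 0 °C; (+)-Ipc2BOMe, −78 °C; BF3·OEt2; 3, −78 °C; then 30% H2O2, KF, KHCO3, THF/MeOH, 23 °C; then K2CO3, MeOH, 23 °C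
Reagents that add atoms: allyl(diisopropylamino)dimethylsilane, C=CC[Si](C)(C)N(C(C)C)C(C)C; hydrogen peroxide, OO
Why: In this Brown-type γ-silylallylboration the (E)-γ-silylallylborane reacts through a chair transition state to give the anti arrangement, the isopinocampheyl groups from (−)-α-pinene direct attack to the aldehyde face that gives 12S, the Tamao oxidation replaces silicon by oxygen with retention (13R), and the basic peroxide/methanol medium removes the acetate.

Step 4
Reactants: 5
Product: 6 (2E,6E,10E)-11-[(4S,5R)-2,2-dimethyl-5-vinyl-1,3-dioxolan-4-yl]-3,7-dimethyldodeca-2,6,10-trien-1-ol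
Conditions: Me2C(OMe)2, PPTS (cat.), acetone, 23 °C; brief aqueous work-up
Reagents that add atoms: 2,2-dimethoxypropane, COC(C)(C)OC
Why: Acid-catalysed transketalisation should close the five-membered dioxolane on the 1,2-diol only, and any mixed ketal on the primary alcohol is lost on work-up.

Step 5
Reactants: 6
Product: 7 (2E,6E,10E)-11-[(4S,5R)-2,2-dimethyl-5-(2-methylprop-1-en-1-yl)-1,3-dioxolan-4-yl]-3,7-dimethyldodeca-2,6,10-trien-1-ol
Conditions: second-generation Grubbs catalyst RuCl2(=CHPh)(H2IMes)(PCy3) (5 mol %), 2-methyl-2-butene (large excess), CH2Cl2, 23 °C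
Reagents that add atoms: 2-methyl-2-butene, CC=C(C)C
Why: In this olefin cross-metathesis the monosubstituted vinyl group is the only alkene that loads the ruthenium carbene readily at room temperature, so it should be capped as the isobutenyl group while the trisubstituted chain alkenes stay untouched.

Step 6
Reactants: 7
Product: 9 (4S,5R)-4-[(2E,6E,10E)-12-bromo-6,10-dimethyldodeca-2,6,10-trien-2-yl]-2,2-dimethyl-5-(2-methylprop-1-en-1-yl)-1,3-dioxolane, via allylic mesylate 8 (not isolated)
Conditions: MsCl, Et3N, THF, −40 °C; then LiBr, THF, 0 °C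
Reagents that add atoms: lithium bromide, [Li+].[Br-]
Why: Mesylation followed by SN2 displacement with bromide at low temperature is the standard way to primary prenyl-type bromides without allylic transposition or loss of E geometry.

Step 7
Reactants: 10 1,3-dithiane; 11 (3-bromopropoxy)(tert-butyl)dimethylsilane
Product: 13 tert-butyl[3-(1,3-dithian-2-yl)propoxy]dimethylsilane, via 2-lithio-1,3-dithiane 12 (not isolated)
Conditions: n-BuLi, THF, −30 °C; then 11, −30 → 0 °C
Reagents that add atoms: none
Why: Corey–Seebach alkylation of the dithiane anion with a primary bromide forms C4–C5 and brings in C2–C4 with C2 at the alcohol level.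

Step 8
Reactants: 13; 14 3-bromo-1-(trimethylsilyl)prop-1-yne
Product: 16 tert-butyldimethyl(3-{2-[3-(trimethylsilyl)prop-2-yn-1-yl]-1,3-dithian-2-yl}propoxy)silane, via lithiated dithiane 15 (not isolated)
Conditions: n-BuLi, THF, −25 °C; then 14, −78 → 0 °C
Reagents that add atoms: none
Why: A second Corey–Seebach alkylation with the reactive propargylic bromide forms C5–C6, and the silyl cap keeps the alkyne from being deprotonated.

Step 9
Reactants: 16
Product: 17 tert-butyldimethyl{3-[2-(prop-2-yn-1-yl)-1,3-dithian-2-yl]propoxy}silane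
Conditions: K2CO3 (cat.), MeOH, 23 °C
Reagents that add atoms: none
Why: Methoxide-mediated protodesilylation cleaves the alkynyl C–Si bond and leaves the silyl ether of the primary alcohol intact.

Step 10
Reactants: 17
Product: 19 methyl 4-{2-[3-(tert-butyldimethylsilyloxy)propyl]-1,3-dithian-2-yl}but-2-ynoate, via lithium acetylide 18 (not isolated)
Conditions: n-BuLi, THF, −78 °C; then ClCO2Me, −78 → 0 °C
Reagents that add atoms: methyl chloroformate, COC(=O)Cl
Why: C-acylation of the lithium acetylide with methyl chloroformate gives the ynoate (C7, C8); the 2,2-disubstituted dithiane has no competing acidic proton.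

Step 11
Reactants: 19
Product: 20 methyl (2Z)-4-{2-[3-(tert-butyldimethylsilyloxy)propyl]-1,3-dithian-2-yl}-3-(trimethylstannyl)but-2-enoate
Conditions: Me3SnSnMe3, MeLi, THF, −20 °C; CuSPh; then 19, −78 → −48 °C, 4 h; MeOH, −48 °C
Reagents that add atoms: hexamethylditin, C[Sn](C)(C)[Sn](C)(C)C
Why: In this Piers stannylcupration under equilibrating conditions the first-formed syn adduct isomerises through the copper allenoate to the chelated isomer, so protonation should give the stannane with tin cis to the ester and the C6 arm trans to it.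

Step 12
Reactants: 20; 9
Product: 21 methyl (2E,5E,9E,13E)-3-({2-[3-(tert-butyldimethylsilyloxy)propyl]-1,3-dithian-2-yl}methyl)-14-[(4S,5R)-2,2-dimethyl-5-(2-methylprop-1-en-1-yl)-1,3-dioxolan-4-yl]-6,10-dimethylpentadeca-2,5,9,13-tetraenoate
Conditions: Pd2(dba)3 (5 mol %), AsPh3 (20 mol %), CuI (20 mol %), NMP, 23 → 40 °C
Reagents that add atoms: none
Why: In this Stille alkenyl–allyl coupling zerovalent palladium ionises the bromide and the alkenyl group is transferred to the primary terminus with retention at both partners, so C1–C1' forms with the chain cis and the tether trans to the ester.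

Step 13
Reactants: 21
Product: 22 methyl (2E,5E,9E,13E)-14-[(4S,5R)-2,2-dimethyl-5-(2-methylprop-1-en-1-yl)-1,3-dioxolan-4-yl]-3-{[2-(3-hydroxypropyl)-1,3-dithian-2-yl]methyl}-6,10-dimethylpentadeca-2,5,9,13-tetraenoate
Conditions: HF·pyridine, pyridine, THF, 0 → 23 °C
Reagents that add atoms: none
Why: Buffered fluoride cleavage of the primary silyl ether avoids both the acid that would open the acetonide and the base that could move the skipped dienoate into conjugation.

Step 14
Reactants: 22
Product: 23 methyl (2E,5E,9E,13E)-14-[(4S,5R)-2,2-dimethyl-5-(2-methylprop-1-en-1-yl)-1,3-dioxolan-4-yl]-6,10-dimethyl-3-{[2-(3-oxopropyl)-1,3-dithian-2-yl]methyl}pentadeca-2,5,9,13-tetraenoate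
Conditions: SO3·pyridine, DMSO, i-Pr2NEt, CH2Cl2, 0 °C
Reagents that add atoms: none
Why: The Parikh–Doering oxidation (activated DMSO) stops at the aldehyde and tolerates the dithiane sulfur atoms, which iodine- or chromium-based oxidants could attack.

Step 15
Reactants: 23
Product: 24 methyl 2-[(8S)-8-{(2E,6E,10E)-11-[(4S,5R)-2,2-dimethyl-5-(2-methylprop-1-en-1-yl)-1,3-dioxolan-4-yl]-3,7-dimethyldodeca-2,6,10-trien-1-yl}-9-oxo-1,5-dithiaspiro[5.5]undecan-8-yl]acetate
Conditions: (5aS,10bR)-2-(pentafluorophenyl)-5a,10b-dihydro-4H,6H-indeno[2,1-b][1,2,4]triazolo[4,3-d][1,4]oxazin-2-ium tetrafluoroborate (20 mol %), KN(SiMe3)2 (18 mol %), toluene, 23 °C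
Reagents that add atoms: none
Why: The triazolylidene freed by the base adds to the C2 aldehyde and proton transfer gives the enaminol (acyl anion equivalent), whose C2 adds to C1, the β-carbon of the enoate; protonation at C7 and loss of the carbene leave the C2 ketone and the CH2CO2Me arm in final form. The closest known reaction is the catalytic asymmetric intramolecular Stetter reaction of aliphatic aldehydes onto (E)-β,β-disubstituted enoates, which sets quaternary centres; the all-carbon six-membered ring formed here lies at the upper edge of its ring-size range. The ring closes in the 6-exo-trig mode (C2 onto C1, C7 exocyclic). The new stereocentre C1 is set by the catalyst: the aminoindanol backbone shields one face of the enaminol so that C2 reaches the Re face of C1 (priorities C7 > C6 > C1'); the descriptor reads S while the dithiane is present and R in the target, with the same spatial arrangement. The step needs conjugate addition to outrun aldol or benzoin self-condensation of the enolisable aldehyde and base-induced migration of the C1=C7 bond toward C1'; the gem-dithio group at C5 (Thorpe–Ingold compression, no enolisable ketone between the reacting ends), the tether-trans enoate geometry, the weakly basic N-C6F5 carbene and a substoichiometric amount of base are there to secure this.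

Step 16
Reactants: 24
Product: 25 methyl 2-[(8S)-8-[(2E,6E,10E,12S,13R)-12,13-dihydroxy-3,7,11,15-tetramethylhexadeca-2,6,10,14-tetraen-1-yl]-9-oxo-1,5-dithiaspiro[5.5]undecan-8-yl]acetate
Conditions: PPTS (0.3 equiv), MeOH, 40 °C
Reagents that add atoms: none
Why: Mild acid-catalysed transketalisation to methanol opens the acetonide at the ketal carbon, not at the allylic C–O bonds, and is done here while the ring is still a robust dithiane ketone.

Step 17
Reactants: 25
Product: 26 methyl 2-[(1R)-1-[(2E,6E,10E,12S,13R)-12,13-dihydroxy-3,7,11,15-tetramethylhexadeca-2,6,10,14-tetraen-1-yl]-2,5-dioxocyclohexyl]acetate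
Conditions: MeI, CaCO3, MeCN/H2O (4:1), 45 °C
Reagents that add atoms: water, O
Why: Alkylative hydrolysis of the dithiane (S-methylation, then hydrolysis) is non-oxidative, so the free 1,2-diol and the four alkenes are not at risk while the C5 ketone is released.

Step 18
Reactants: 26
Product: 27 methyl 2-[(1R)-1-[(2E,6E,10E,12S,13R)-3,7,11,15-tetramethyl-12,13-bis(trimethylsilyloxy)hexadeca-2,6,10,14-tetraen-1-yl]-2,5-bis(trimethylsilyloxy)cyclohexa-2,4-dien-1-yl]acetate
Conditions: TMSOTf, Et3N, CH2Cl2, 0 °C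
Reagents that add atoms: trimethylsilyl trifluoromethanesulfonate, C[Si](C)(C)OS(=O)(=O)C(F)(F)F
Why: Soft enolisation with silyl triflate and amine silylates both ketones and both alcohols; C2 can enolise only toward C3 because C1 is quaternary, and a C5=C6 enol ether regioisomer would lead to the same product in step 19.

Step 19
Reactants: 27
Product: 29 methyl 2-[(1R)-1-[(2E,6E,10E,12S,13R)-12,13-dihydroxy-3,7,11,15-tetramethylhexadeca-2,6,10,14-tetraen-1-yl]-2,5-dioxocyclohex-3-en-1-yl]acetate (CNP0122011.2), via bis(trimethylsilyl) ether 28 (not isolated)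
Conditions: Pd(OAc)2 (1.2 equiv), MeCN, 23 °C; then AcOH/THF/H2O, 23 °C
Reagents that add atoms: none
Why: In this Saegusa–Ito oxidation divalent palladium attacks the silyl enol ether at C3 or C4 and the only alkene that can form is C3=C4, because C1 carries no hydrogen; the mild aqueous acid then removes the two silyl ethers without endangering the ene-dione or the allylic diol.

**Compound list**

1 | (2E,6E)-farnesyl acetate | CC(C)=CCC/C(C)=C/CC/C(C)=C/COC(C)=O | starting material
2 | (2E,6E,10E)-12-hydroxy-3,7,11-trimethyldodeca-2,6,10-trien-1-yl acetate | CC(=O)OC/C=C(\C)CC/C=C(\C)CC/C=C(\C)CO | intermediate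
3 | (2E,6E,10E)-3,7,11-trimethyl-12-oxododeca-2,6,10-trien-1-yl acetate | CC(=O)OC/C=C(\C)CC/C=C(\C)CC/C=C(\C)C=O | intermediate
4 | (2E,6E,10E,12S,13R)-12-{bis[(1S,2R,3S,5S)-2,6,6-trimethylbicyclo[3.1.1]hept-3-yl]boryloxy}-13-[(diisopropylamino)dimethylsilyl]-3,7,11-trimethylpentadeca-2,6,10,14-tetraen-1-yl acetate (formed in the flask) | CC(=O)OC/C=C(\C)CC/C=C(\C)CC/C=C(\C)[C@H](OB([C@H]1C[C@H]2C[C@@H]([C@@H]1C)C2(C)C)[C@H]1C[C@H]2C[C@@H]([C@@H]1C)C2(C)C)[C@H]([Si](C)(C)N(C(C)C)C(C)C)C=C | intermediate
5 | (2E,6E,10E,12S,13R)-3,7,11-trimethylpentadeca-2,6,10,14-tetraene-1,12,13-triol | OC/C=C(\C)CC/C=C(\C)CC/C=C(\C)[C@H](O)[C@H](O)C=C | intermediate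
6 | (2E,6E,10E)-11-[(4S,5R)-2,2-dimethyl-5-vinyl-1,3-dioxolan-4-yl]-3,7-dimethyldodeca-2,6,10-trien-1-ol | OC/C=C(\C)CC/C=C(\C)CC/C=C(\C)[C@H](OC1(C)C)[C@H](O1)C=C | intermediate
7 | (2E,6E,10E)-11-[(4S,5R)-2,2-dimethyl-5-(2-methylprop-1-en-1-yl)-1,3-dioxolan-4-yl]-3,7-dimethyldodeca-2,6,10-trien-1-ol | OC/C=C(\C)CC/C=C(\C)CC/C=C(\C)[C@H](OC1(C)C)[C@H](O1)C=C(C)C | intermediate
8 | methanesulfonate of 7 (formed in the flask) | CS(=O)(=O)OC/C=C(\C)CC/C=C(\C)CC/C=C(\C)[C@H](OC1(C)C)[C@H](O1)C=C(C)C | intermediate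
9 | (4S,5R)-4-[(2E,6E,10E)-12-bromo-6,10-dimethyldodeca-2,6,10-trien-2-yl]-2,2-dimethyl-5-(2-methylprop-1-en-1-yl)-1,3-dioxolane | BrC/C=C(\C)CC/C=C(\C)CC/C=C(\C)[C@H](OC1(C)C)[C@H](O1)C=C(C)C | intermediate
10 | 1,3-dithiane | C1CSCSC1 | starting material
11 | (3-bromopropoxy)(tert-butyl)dimethylsilane | CC(C)(C)[Si](C)(C)OCCCBr | starting material
12 | 2-lithio-1,3-dithiane (formed in the flask) | [Li]C1SCCCS1 | intermediate
13 | tert-butyl[3-(1,3-dithian-2-yl)propoxy]dimethylsilane | CC(C)(C)[Si](C)(C)OCCCC1SCCCS1 | intermediate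
14 | 3-bromo-1-(trimethylsilyl)prop-1-yne | C[Si](C)(C)C#CCBr | starting material
15 | 2-lithio derivative of 13 (formed in the flask) | [Li]C1(CCCO[Si](C)(C)C(C)(C)C)SCCCS1 | intermediate
16 | tert-butyldimethyl(3-{2-[3-(trimethylsilyl)prop-2-yn-1-yl]-1,3-dithian-2-yl}propoxy)silane | CC(C)(C)[Si](C)(C)OCCCC1(CC#C[Si](C)(C)C)SCCCS1 | intermediate
17 | tert-butyldimethyl{3-[2-(prop-2-yn-1-yl)-1,3-dithian-2-yl]propoxy}silane | CC(C)(C)[Si](C)(C)OCCCC1(CC#C)SCCCS1 | intermediate
18 | lithium acetylide of 17 (formed in the flask) | [Li]C#CCC1(CCCO[Si](C)(C)C(C)(C)C)SCCCS1 | intermediate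
19 | methyl 4-{2-[3-(tert-butyldimethylsilyloxy)propyl]-1,3-dithian-2-yl}but-2-ynoate | COC(=O)C#CCC1(CCCO[Si](C)(C)C(C)(C)C)SCCCS1 | intermediate
20 | methyl (2Z)-4-{2-[3-(tert-butyldimethylsilyloxy)propyl]-1,3-dithian-2-yl}-3-(trimethylstannyl)but-2-enoate | COC(=O)/C=C(/CC1(CCCO[Si](C)(C)C(C)(C)C)SCCCS1)[Sn](C)(C)C | intermediate
21 | methyl (2E,5E,9E,13E)-3-({2-[3-(tert-butyldimethylsilyloxy)propyl]-1,3-dithian-2-yl}methyl)-14-[(4S,5R)-2,2-dimethyl-5-(2-methylprop-1-en-1-yl)-1,3-dioxolan-4-yl]-6,10-dimethylpentadeca-2,5,9,13-tetraenoate | COC(=O)/C=C(/CC1(CCCO[Si](C)(C)C(C)(C)C)SCCCS1)C/C=C(\C)CC/C=C(\C)CC/C=C(\C)[C@H](OC2(C)C)[C@H](O2)C=C(C)C | intermediate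
22 | 3-hydroxypropyl analogue of 21 (silyl ether cleaved) | COC(=O)/C=C(/CC1(CCCO)SCCCS1)C/C=C(\C)CC/C=C(\C)CC/C=C(\C)[C@H](OC2(C)C)[C@H](O2)C=C(C)C | intermediate
23 | 3-oxopropyl analogue of 21 ((E)-enoate aldehyde, precursor of the ring closure) | COC(=O)/C=C(/CC1(CCC=O)SCCCS1)C/C=C(\C)CC/C=C(\C)CC/C=C(\C)[C@H](OC2(C)C)[C@H](O2)C=C(C)C | intermediate
24 | methyl 2-[(8S)-8-{(2E,6E,10E)-11-[(4S,5R)-2,2-dimethyl-5-(2-methylprop-1-en-1-yl)-1,3-dioxolan-4-yl]-3,7-dimethyldodeca-2,6,10-trien-1-yl}-9-oxo-1,5-dithiaspiro[5.5]undecan-8-yl]acetate | COC(=O)C[C@@]1(C/C=C(\C)CC/C=C(\C)CC/C=C(\C)[C@H](OC3(C)C)[C@H](O3)C=C(C)C)CC2(SCCCS2)CCC1=O | intermediate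
25 | methyl 2-[(8S)-8-[(2E,6E,10E,12S,13R)-12,13-dihydroxy-3,7,11,15-tetramethylhexadeca-2,6,10,14-tetraen-1-yl]-9-oxo-1,5-dithiaspiro[5.5]undecan-8-yl]acetate | COC(=O)C[C@@]1(C/C=C(\C)CC/C=C(\C)CC/C=C(\C)[C@H](O)[C@H](O)C=C(C)C)CC2(SCCCS2)CCC1=O | intermediate
26 | methyl 2-[(1R)-1-[(2E,6E,10E,12S,13R)-12,13-dihydroxy-3,7,11,15-tetramethylhexadeca-2,6,10,14-tetraen-1-yl]-2,5-dioxocyclohexyl]acetate | COC(=O)C[C@@]1(C/C=C(\C)CC/C=C(\C)CC/C=C(\C)[C@H](O)[C@H](O)C=C(C)C)CC(=O)CCC1=O | intermediate
27 | methyl 2-[(1R)-1-[(2E,6E,10E,12S,13R)-3,7,11,15-tetramethyl-12,13-bis(trimethylsilyloxy)hexadeca-2,6,10,14-tetraen-1-yl]-2,5-bis(trimethylsilyloxy)cyclohexa-2,4-dien-1-yl]acetate | COC(=O)C[C@@]1(C/C=C(\C)CC/C=C(\C)CC/C=C(\C)[C@H](O[Si](C)(C)C)[C@H](O[Si](C)(C)C)C=C(C)C)CC(O[Si](C)(C)C)=CC=C1O[Si](C)(C)C | intermediate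
28 | methyl 2-[(1R)-1-[(2E,6E,10E,12S,13R)-3,7,11,15-tetramethyl-12,13-bis(trimethylsilyloxy)hexadeca-2,6,10,14-tetraen-1-yl]-2,5-dioxocyclohex-3-en-1-yl]acetate (formed in the flask) | COC(=O)C[C@@]1(C/C=C(\C)CC/C=C(\C)CC/C=C(\C)[C@H](O[Si](C)(C)C)[C@H](O[Si](C)(C)C)C=C(C)C)CC(=O)C=CC1=O | intermediate
29 | methyl 2-[(1R)-1-[(2E,6E,10E,12S,13R)-12,13-dihydroxy-3,7,11,15-tetramethylhexadeca-2,6,10,14-tetraen-1-yl]-2,5-dioxocyclohex-3-en-1-yl]acetate (CNP0122011.2) | COC(=O)C[C@@]1(C/C=C(\C)CC/C=C(\C)CC/C=C(\C)[C@H](O)[C@H](O)C=C(C)C)CC(=O)C=CC1=O | target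

**Count and risks**

Total steps: 19. Longest linear sequence: 14 steps (steps 1–6 and 12–19, from farnesyl acetate); the dithiane branch (steps 7–11) joins at step 12.

Most likely to fail:

1. Step 15. The enaminol may close the six-membered ring too slowly, so that aldol self-condensation of the enolisable aldehyde and base-induced migration of the C1=C7 bond take over; face selection at C1 may also be weak. The fallback sets out from 23 and replaces the polar closure by a radical one. Buffered chlorite oxidation (NaClO2, NaH2PO4, 2-methyl-2-butene, t-BuOH/H2O) would give the carboxylic acid F1. Treatment with PhSeSePh and PBu3 would give the Se-phenyl selenoester F2. Bu3SnH and AIBN in dilute benzene at 80 °C would then generate the C2 acyl radical, which closes 6-exo onto C1. This closure is not under catalyst control, so 24 would be formed together with its C1 epimer F3, to be removed by preparative HPLC. The route is rejoined at 24.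

2. Step 12. Tin-to-palladium transfer from the ester-chelated, hindered alkenylstannane may be slow, which leaves time for homocoupling of the bromide and for E/Z scrambling of the allyl-palladium species at C2'=C3'. The fallback sets out from 20 and uses a more nucleophilic alkenyl metal. Iododestannylation (I2, CH2Cl2, 0 °C) would give the (Z)-β-iodoenoate F4. Iodine–magnesium exchange (i-PrMgCl·LiCl, THF, −40 °C) and ZnCl2 would give the alkenylzinc chloride F5. Negishi alkenyl–allyl coupling of F5 with 9 under Pd(PPh3)4 returns to the route at 21.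

3. Step 19. The palladium salt may be held by the polyene chain, or the palladium enolate may be protonated before β-hydride elimination, so that the saturated dione is recovered. The fallback sets out from 27 and uses selenoxide elimination. PhSeCl (CH2Cl2, −78 °C) followed by a mildly acidic work-up would give the α-phenylselanyl dione F6, as C3 epimers with the silyl groups lost. One equivalent of mCPBA at −78 °C, then i-Pr2NH on warming, would bring about syn-elimination across C3–C4 and give 29 directly.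

**Further compounds**

F1 | step 15 | carboxylic acid from 23 (3-oxopropyl oxidised to 2-carboxyethyl) | COC(=O)/C=C(/CC1(CCC(O)=O)SCCCS1)C/C=C(\C)CC/C=C(\C)CC/C=C(\C)[C@H](OC2(C)C)[C@H](O2)C=C(C)C
F2 | step 15 | Se-phenyl selenoester of F1 | COC(=O)/C=C(/CC1(CCC(=O)[Se]c2ccccc2)SCCCS1)C/C=C(\C)CC/C=C(\C)CC/C=C(\C)[C@H](OC3(C)C)[C@H](O3)C=C(C)C
F3 | step 15 | C1 epimer of 24 (8R) | COC(=O)C[C@]1(C/C=C(\C)CC/C=C(\C)CC/C=C(\C)[C@H](OC3(C)C)[C@H](O3)C=C(C)C)CC2(SCCCS2)CCC1=O
F4 | step 12 | methyl (2Z)-4-{2-[3-(tert-butyldimethylsilyloxy)propyl]-1,3-dithian-2-yl}-3-iodobut-2-enoate | COC(=O)/C=C(/CC1(CCCO[Si](C)(C)C(C)(C)C)SCCCS1)I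
F5 | step 12 | alkenylzinc chloride from F4 (zinc in place of iodine) | COC(=O)/C=C(/CC1(CCCO[Si](C)(C)C(C)(C)C)SCCCS1)[Zn]Cl
F6 | step 19 | methyl 2-[(1R)-1-[(2E,6E,10E,12S,13R)-12,13-dihydroxy-3,7,11,15-tetramethylhexadeca-2,6,10,14-tetraen-1-yl]-2,5-dioxo-3-(phenylselanyl)cyclohexyl]acetate (C3 epimers) | COC(=O)C[C@@]1(C/C=C(\C)CC/C=C(\C)CC/C=C(\C)[C@H](O)[C@H](O)C=C(C)C)CC(=O)CC([Se]c2ccccc2)C1=O
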